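**Retrosynthetic overview**

1. The target comes from a β-keto lactone by enol triflate reduction; the furan-fused cycloheptanone (ring C) is closed before that by an intramolecular Friedel–Crafts Michael addition of a 3-furyl carbinol (from 3-bromofuran and a side-chain aldehyde) onto the ring-B enone.
2. Ring B (the cyclohexene) and the γ-lactone arise together in the key step: a tethered diazoacetate carbon inserts into the C(=O)–C(quaternary) bond of a 4-hydroxycyclopentenone (five → six).
3. Enabling feature: the ring-B carbon that carries the lactone C=O sits between the ring-B C3 (a ketone until the last step) and the quaternary ring-fusion carbon that carries the lactone CH2–O. This CH(C=O) unit tied back by O–CH2 is the retron of a diazoacetate C–C insertion delivered through a three-atom ester tether.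
4. The hydrindane precursor comes from a Hajos–Parrish enedione: the angular CH3 becomes CH2OH by hydroxyl-directed C–H silylation, the tertiary OH comes from a singlet-oxygen ene reaction, and ring A is dressed by deconjugative allylation, methylenation/allylic oxidation/isomerisation and hydride reduction.
5. Order of ring formation: cyclopentane (bought) → ring A (aldol) → ring B + lactone (key step) → ring C (furan Michael).

Key step: step 17

**Remarks on the chemistry**

- Locants used in the names: C1 (CH bearing the furan), C2, C3, C4 (lactone α-carbon, absent before step 17), C5 (quaternary, bears C19H2–O), C6, C7 (CH–OAc), C8 (CH–C17H3), C9 (quaternary, bears C20H3 and C11H2), C10 (C–OH), C12 (ketone), C18 (lactone C=O). "α" is the face of C19; "β" is the opposite face.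
- The carbinol centres C7 in 11 and C12 in 29 and 30 should form as epimer mixtures that converge on oxidation; their SMILES leave that centre open.
- Aldehyde 25 is expected to sit largely as the cyclic hemiacetal with the C10 hydroxyl; it is drawn and used as the open form.

**Route**

Step 1
Reactants: 1 2-methylcyclopentane-1,3-dione; 2 pent-1-en-3-one
Product: 3 2-methyl-2-(3-oxopentyl)cyclopentane-1,3-dione
Conditions: Et3N (0.1 equiv), MeCN, 20 °C
Reagents that add atoms: none
Why: Michael addition of the acidic 2-alkyl-1,3-dione to the vinyl ketone; no stereocentre is formed.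

Step 2
Reactants: 3 trione
Product: 4 (7aR)-4,7a-dimethyl-2,3,7,7a-tetrahydro-1H-indene-1,5(6H)-dione
Conditions: (R)-phenylalanine (1 equiv), (±)-camphor-10-sulfonic acid (0.5 equiv), DMF, 30 → 70 °C
Reagents that add atoms: none
Why: Hajos–Parrish enamine aldol cyclisation and dehydration; the (R)-amino acid differentiates the two enantiotopic ring carbonyls and should set the quaternary carbon C5 as R, the mirror image of the product obtained with the (S)-amino acid.

Step 3
Reactants: 4 enedione
Product: 5 (1R,7aR)-1-hydroxy-4,7a-dimethyl-1,2,3,6,7,7a-hexahydro-5H-inden-5-one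
Conditions: NaBH4 (0.3 equiv), EtOH, −20 °C
Reagents that add atoms: none
Why: chemoselective borohydride reduction of the saturated cyclopentanone beside the enone; hydride enters anti to the angular methyl, so the C3 hydroxyl ends cis to it.

Step 4
Reactants: 5 hydroxy enone
Product: 6 C3 TBS ether
Conditions: TBSCl, imidazole, DMF, 20 °C
Reagents that add atoms: tert-butyldimethylsilyl chloride CC(C)(C)[Si](C)(C)Cl
Why: standard silylation of a secondary alcohol to mask C3 through the base and hydride steps.

Step 5
Reactants: 6 silyl ether enone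
Product: 7 C9-allyl β,γ-unsaturated ketone
Conditions: KOtBu, tBuOH/THF, 0 °C; allyl bromide, 0 → 20 °C
Reagents that add atoms: allyl bromide C=CCBr
Why: deconjugative α-alkylation of the thermodynamic dienolate; the electrophile approaches C9 anti to the angular methyl and the OTBS group (allyl β, C20 α) and the olefin moves to C1=C10.

Step 6
Reactants: 7 allyl ketone
Product: 8 C12 aldehyde
Conditions: OsO4 (2 mol%), NaIO4, 2,6-lutidine, dioxane/H2O, 20 °C
Reagents that add atoms: sodium periodate [Na+].[O-]I(=O)(=O)=O; osmium tetroxide O=[Os](=O)(=O)=O (catalytic oxygen carrier)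
Why: Lemieux–Johnson cleavage; the terminal vinyl group should react far faster than the trisubstituted olefin buried between two quaternary carbons.

Step 7
Reactants: 8 keto aldehyde
Product: 9 dioxolane acetal
Conditions: (Me3SiOCH2)2, Me3SiOTf (5 mol%), CH2Cl2, −78 °C
Reagents that add atoms: 1,2-bis(trimethylsilyloxy)ethane C[Si](C)(C)OCCO[Si](C)(C)C
Why: silyl-triflate-catalysed acetalisation at low temperature is aldehyde-selective and leaves the neopentyl ketone alone.

Step 8
Reactants: 9 acetal ketone
Product: 10 C8-methylene compound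
Conditions: Ph3PCH3Br, KOtBu, toluene, 90 °C
Reagents that add atoms: methyltriphenylphosphonium bromide C[P+](c1ccccc1)(c1ccccc1)c1ccccc1.[Br-]
Why: Wittig methylenation of a hindered ketone with excess salt-free ylide at elevated temperature.

Step 9
Reactants: 10 exocyclic olefin
Product: 11 C7 allylic alcohol
Conditions: SeO2 (0.3 equiv), tBuOOH, CH2Cl2, 20 °C
Reagents that add atoms: tert-butyl hydroperoxide CC(C)(C)OO; selenium dioxide O=[Se]=O (catalytic oxygen carrier)
Why: Riley allylic oxidation; C7 holds the only allylic hydrogens of the exocyclic olefin, while the ring olefin has none on its substituted end, and the C7 configuration does not matter.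

Step 10
Reactants: 11 allylic alcohol
Product: 12 C7 ketone with 8α-methyl
Conditions: CpRu(PPh3)2Cl (5 mol%), Et3NHPF6 (10 mol%), dioxane, 100 °C; then DBU, 20 °C
Reagents that add atoms: none
Why: ruthenium-hydride redox isomerisation of an allylic alcohol to the saturated ketone, which leaves isolated olefins alone; base equilibration should place the new C8 methyl equatorial, cis to the C9 methyl.

Step 11
Reactants: 12 C7 ketone
Product: 14 C7 acetate, via lithium C7-alkoxide 13 (not isolated)
Conditions: LiBH(sBu)3, THF, −78 °C; then Ac2O, DMAP, −78 → 20 °C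
Reagents that add atoms: acetic anhydride CC(=O)OC(C)=O
Why: bulky-hydride reduction; axial approach is blocked by the two syn-axial carbons C19 and C20, so hydride comes from the β face and gives the axial 7α-alkoxide, which is acetylated in the same flask.

Step 12
Reactants: 14 acetate silyl ether
Product: 15 C3 alcohol
Conditions: HF·pyridine, THF, 0 → 20 °C
Reagents that add atoms: none
Why: fluoride cleavage of the silyl ether under buffered conditions that spare the acetate and the dioxolane.

Step 13
Reactants: 15 C3 alcohol
Product: 18 C3/C19 diol, via hydridosilyl ether 16 (not isolated), via oxasilolane 17 (not isolated)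
Conditions: Et2SiH2, [Ir(cod)OMe]2 (0.5 mol%), THF, 20 °C; then [Ir(cod)OMe]2 (2 mol%), 3,4,7,8-tetramethyl-1,10-phenanthroline, norbornene, THF, 120 °C; then H2O2, KHCO3, MeOH/THF, 50 °C
Reagents that add atoms: hydrogen peroxide OO; diethylsilane CC[SiH2]CC (silicon of 16 and 17 only)
Why: iridium-catalysed hydroxyl-directed γ-C–H silylation followed by Tamao–Fleming oxidation; the silyl ether is cis to the angular methyl, whose primary C–H closes the five-membered oxasilolane, and C–Si goes to C–O without touching a stereocentre.

Step 14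
Reactants: 18 diol
Product: 20 triol, via C10 hydroperoxide 19 (not isolated)
Conditions: O2, hν, tetraphenylporphyrin, CH2Cl2, −20 °C; then PPh3
Reagents that add atoms: dioxygen O=O
Why: Schenck ene reaction; only C2 carries allylic hydrogens, so oxygen must add to C10 with the olefin shifting to C1=C2, and singlet oxygen should attack the β face opposite to C19 and C20, setting the C10 carbinol.

Step 15
Reactants: 20 triol
Product: 21 hydroxy cyclopentenone
Conditions: MnO2, CH2Cl2, 20 °C
Reagents that add atoms: none
Why: MnO2 oxidises only the allylic secondary alcohol; the primary neopentyl and the tertiary hydroxyl are inert.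

Step 16
Reactants: 21 hydroxy cyclopentenone
Product: 22 C19 diazoacetate
Conditions: TsNHN=CHCOCl, PhNMe2, CH2Cl2, 0 °C; then Et3N
Reagents that add atoms: glyoxylic acid chloride p-toluenesulfonylhydrazone Cc1ccc(cc1)S(=O)(=O)NN=CC(Cl)=O
Why: acylation of the only acylable (primary) hydroxyl, then base-induced loss of sulfinate from the tosylhydrazone to unveil the diazoacetate.

Step 17
Reactants: 22 diazoacetate
Product: 24 β-keto lactone enone, via diazonium betaine 23 (not isolated)
Conditions: Sc(OTf)3 (20 mol%), CH2Cl2, −20 → 20 °C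
Reagents that add atoms: none
Why: Proposed new method: the Lewis acid activates the cyclopentenone carbonyl, the nucleophilic diazo carbon adds to it through the CH2–O–C(=O) tether to give the six-membered betaine 23, and the ring bond to the quaternary carbon C5, anti-periplanar to the departing N2, undergoes a 1,2-shift. The closest known reactions are the Lewis-acid-promoted diazoacetate homologation of cyclic ketones (Tiffeneau–Demjanov / Büchner–Curtius–Schlotterbeck type) and its nitrogen counterpart, the intramolecular Schmidt reaction, in which the tethered α-carbon is the one that migrates. Ring B closes by this 1,2-shift ring expansion of the cyclopentenone (five → six), and the γ-lactone closes by 6-exo-trig carbonyl addition followed by contraction of that transient ring to five as C5 moves from C3 to C4. C5 migrates with retention (set in step 2), C10 is untouched, and the new C4 centre is forced cis by the lactone fusion and is removed in steps 22–23. The step needs migration of the sp3 quaternary carbon instead of the vinyl carbon and no oxirane formation; the tether secures this because only the ring bond C3–C5 can lie anti to an equatorial diazonium group in the cyclic betaine. Carbonyl addition is favoured over reaction at the enone olefin because only the C=O lies within reach of the three-atom tether.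

Step 18
Reactants: 24 β-keto lactone acetal
Product: 25 C12 aldehyde
Conditions: pyridinium p-toluenesulfonate, acetone/H2O, 40 °C
Reagents that add atoms: water O
Why: mild acid hydrolysis of the dioxolane; the γ-hydroxy enone and the β-keto lactone cannot eliminate or retro-aldolise.

Step 19
Reactants: 25 aldehyde; 26 3-bromofuran
Product: 29 furyl carbinol, via 3-furyllithium 27 (not isolated), via 3-furyltitanium triisopropoxide 28 (not isolated)
Conditions: 26, nBuLi, THF, −78 °C; ClTi(OiPr)3; then 25, −78 → 0 °C (excess reagent)
Reagents that add atoms: none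
Why: aryltitanium reagents add to aldehydes chemoselectively beside ketone, lactone and acetate; the excess absorbs the acidic β-keto lactone and hydroxyl protons, and the C12 epimers converge in step 21.

Step 20
Reactants: 29 furyl carbinol
Product: 30 ring-C carbinol
Conditions: Sc(OTf)3 (10 mol%), MeCN, 0 → 20 °C
Reagents that add atoms: none
Why: intramolecular Friedel–Crafts-type Michael addition (7-exo-trig); chelation of the β-keto lactone activates the enone, the furan α-carbon next to the side chain is the only one in reach, and the tether from the β-oriented C11 delivers it to the β face of C1, setting that stereocentre.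

Step 21
Reactants: 30 ring-C carbinol
Product: 31 C12 ketone
Conditions: MnO2, CH2Cl2, 20 °C
Reagents that add atoms: none
Why: MnO2 oxidation of the furan-activated secondary carbinol; the tertiary alcohol and the β-keto lactone are inert.

Step 22
Reactants: 31 β-keto lactone
Product: 32 enol triflate
Conditions: NaH (1.05 equiv), PhNTf2, THF, 0 °C
Reagents that add atoms: N-phenyl-bis(trifluoromethanesulfonimide) O=S(=O)(N(c1ccccc1)S(=O)(=O)C(F)(F)F)C(F)(F)F
Why: one equivalent of base deprotonates only the β-keto lactone (most acidic site), and its enolate is triflated on the ketone oxygen to give the C3=C4 enol triflate.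

Step 23
Reactants: 32 enol triflate
Product: 33 target
Conditions: Pd(OAc)2, PPh3, HCO2H, Bu3N, DMF, 60 °C
Reagents that add atoms: none
Why: palladium-catalysed formate reduction of an enol triflate gives the α,β-unsaturated lactone with C3–H; no stereocentre is affected.

**Compound list**

1 | 2-methylcyclopentane-1,3-dione | CC1C(=O)CCC1=O | starting material
2 | pent-1-en-3-one (ethyl vinyl ketone) | CCC(=O)C=C | starting material
3 | 2-methyl-2-(3-oxopentyl)cyclopentane-1,3-dione | CCC(=O)CCC1(C)C(=O)CCC1=O | intermediate
4 | (7aR)-4,7a-dimethyl-2,3,7,7a-tetrahydro-1H-indene-1,5(6H)-dione | O=C1CC[C@@]2(C)C(=O)CCC2=C1C | intermediate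
5 | (1R,7aR)-1-hydroxy-4,7a-dimethyl-1,2,3,6,7,7a-hexahydro-5H-inden-5-one (OH cis to angular methyl) | O=C1CC[C@@]2(C)[C@H](O)CCC2=C1C | intermediate
6 | tert-butyldimethylsilyl ether of 5 | O=C1CC[C@@]2(C)[C@H](O[Si](C)(C)C(C)(C)C)CCC2=C1C | intermediate
7 | C9-allyl ketone: C9 quaternary (allyl β, methyl α), C1=C10 olefin, C3 α-OTBS | O=C1CC[C@@]2(C)[C@H](O[Si](C)(C)C(C)(C)C)CC=C2[C@@]1(C)CC=C | intermediate
8 | C12 aldehyde (C9–CH2–CHO in place of allyl) | O=C1CC[C@@]2(C)[C@H](O[Si](C)(C)C(C)(C)C)CC=C2[C@@]1(C)CC=O | intermediate
9 | 1,3-dioxolane acetal of 8 | O=C1CC[C@@]2(C)[C@H](O[Si](C)(C)C(C)(C)C)CC=C2[C@@]1(C)CC1OCCO1 | intermediate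
10 | C8 exocyclic methylene compound | C=C1CC[C@@]2(C)[C@H](O[Si](C)(C)C(C)(C)C)CC=C2[C@@]1(C)CC1OCCO1 | intermediate
11 | C7 allylic alcohol (C7 epimers) with C8 methylene | C=C1C(O)C[C@@]2(C)[C@H](O[Si](C)(C)C(C)(C)C)CC=C2[C@@]1(C)CC1OCCO1 | intermediate
12 | C7 ketone with 8α-methyl (cis to the C9 methyl) | C[C@@H]1C(=O)C[C@@]2(C)[C@H](O[Si](C)(C)C(C)(C)C)CC=C2[C@@]1(C)CC1OCCO1 | intermediate
13 | lithium 7α-alkoxide | [Li+].[O-][C@@H]1C[C@@]2(C)[C@H](O[Si](C)(C)C(C)(C)C)CC=C2[C@@](C)(CC2OCCO2)[C@@H]1C | intermediate
14 | 7α-acetate (acetoxy, C17, C19 and C20 all on the α face) | CC(=O)O[C@@H]1C[C@@]2(C)[C@H](O[Si](C)(C)C(C)(C)C)CC=C2[C@@](C)(CC2OCCO2)[C@@H]1C | intermediate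
15 | C3 α-alcohol | CC(=O)O[C@@H]1C[C@@]2(C)[C@H](O)CC=C2[C@@](C)(CC2OCCO2)[C@@H]1C | intermediate
16 | diethyl(hydrido)silyl ether of 15 | CC(=O)O[C@@H]1C[C@@]2(C)[C@H](O[SiH](CC)CC)CC=C2[C@@](C)(CC2OCCO2)[C@@H]1C | intermediate
17 | oxasilolane (O3–SiEt2–C19, cis-fused to the cyclopentene) | CC(=O)O[C@@H]1C[C@]23C[Si](CC)(CC)O[C@@H]3CC=C2[C@@](C)(CC2OCCO2)[C@@H]1C | intermediate
18 | C3/C19 diol (C5 now bears CH2OH, α) | CC(=O)O[C@@H]1C[C@@]2(CO)[C@H](O)CC=C2[C@@](C)(CC2OCCO2)[C@@H]1C | intermediate
19 | C10 β-hydroperoxide with C1=C2 olefin | CC(=O)O[C@@H]1C[C@@]2(CO)[C@H](O)C=C[C@]2(OO)[C@@](C)(CC2OCCO2)[C@@H]1C | intermediate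
20 | triol (C10 β-OH, C3 α-OH, C19 OH) | CC(=O)O[C@@H]1C[C@@]2(CO)[C@H](O)C=C[C@]2(O)[C@@](C)(CC2OCCO2)[C@@H]1C | intermediate
21 | 4-hydroxycyclopentenone (C3 ketone, C1=C2, C10 β-OH, C19 OH) | CC(=O)O[C@@H]1C[C@@]2(CO)C(=O)C=C[C@]2(O)[C@@](C)(CC2OCCO2)[C@@H]1C | intermediate
22 | C19 diazoacetate of 21 | CC(=O)O[C@@H]1C[C@@]2(COC(=O)C=[N+]=[N-])C(=O)C=C[C@]2(O)[C@@](C)(CC2OCCO2)[C@@H]1C | intermediate
23 | diazonium betaine (C4 bonded to C3; metal-bound alkoxide at C3) | CC(=O)O[C@@H]1C[C@@]23COC(=O)C([N+]#N)C2([O-])C=C[C@]3(O)[C@@](C)(CC2OCCO2)[C@@H]1C | intermediate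
24 | ring-B enone β-keto lactone (C3 ketone, C1=C2, cis-fused γ-lactone at C4–C5, C10 β-OH; largely enolised) | CC(=O)O[C@@H]1C[C@@]23COC(=O)[C@@H]2C(=O)C=C[C@]3(O)[C@@](C)(CC2OCCO2)[C@@H]1C | intermediate
25 | C12 aldehyde of 24 (in equilibrium with the C10–O hemiacetal) | CC(=O)O[C@@H]1C[C@@]23COC(=O)[C@@H]2C(=O)C=C[C@]3(O)[C@@](C)(CC=O)[C@@H]1C | intermediate
26 | 3-bromofuran | Brc1ccoc1 | starting material
27 | 3-furyllithium | [Li]c1ccoc1 | intermediate
28 | 3-furyltitanium triisopropoxide | CC(C)O[Ti](OC(C)C)(OC(C)C)c1ccoc1 | intermediate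
29 | 3-furyl carbinol at C12 (C12 epimers) | CC(=O)O[C@@H]1C[C@@]23COC(=O)[C@@H]2C(=O)C=C[C@]3(O)[C@@](C)(CC(O)c2ccoc2)[C@@H]1C | intermediate
30 | pentacyclic carbinol: furan C2 bonded to C1 (β), ring C closed, C12 OH (epimers) | CC(=O)O[C@@H]1C[C@@]23COC(=O)[C@@H]2C(=O)C[C@H]2c4occc4C(O)C[C@@](C)([C@@H]1C)[C@@]23O | intermediate
31 | C12 ketone (β-keto lactone still at C3/C4) | CC(=O)O[C@@H]1C[C@@]23COC(=O)[C@@H]2C(=O)C[C@H]2c4occc4C(=O)C[C@@](C)([C@@H]1C)[C@@]23O | intermediate
32 | C3 enol triflate (C3=C4) | CC(=O)O[C@@H]1C[C@@]23COC(=O)C2=C(OS(=O)(=O)C(F)(F)F)C[C@H]2c4occc4C(=O)C[C@@](C)([C@@H]1C)[C@@]23O | intermediate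
33 | CNP0329797.2 | CC(=O)O[C@@H]1C[C@@]23COC(=O)C2=CC[C@H]2c4occc4C(=O)C[C@@](C)([C@@H]1C)[C@@]23O | target

**Step count and risks**

Total step count: 23. Longest linear sequence: 23 steps (1/2 → 33); 3-bromofuran enters in step 19.

Steps most likely to fail:

1. Step 17 (proposed method). The vinyl carbon could migrate in place of the quaternary carbon (bridged isomer), the alkoxide could close an oxirane onto the diazonium carbon, or nitrogen could be lost before the C–C bond forms. Fallback: set out from 21 and run the known intermolecular Lewis-acid homologation with ethyl diazoacetate and BF3·OEt2 in CH2Cl2 at 0 °C to the ring-expanded β-keto ethyl ester F1. Warming F1 with pyridinium p-toluenesulfonate in toluene lactonises the C19 hydroxyl onto the ester and returns to the route at 24.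

2. Step 20. Reversible oxa-Michael addition of the free C12 hydroxyl, or its ionisation and capture by the C10 hydroxyl, could outrun a slow seven-membered ring closure. Fallback: set out from 29, mask the carbinol as the triethylsilyl ether F2 (Et3SiCl, imidazole), cyclise the ether with Me2AlCl at −78 °C to the silylated ring-C compound F3, and cleave the silyl group with HF·pyridine to come back at 30.

3. Step 10. The ruthenium hydride may fail to engage the hindered 2-substituted allylic alcohol or may migrate the ring olefin. Fallback: set out from 11, oxidise with MnO2 to the exo-methylene ketone F4, then deliver hydride in a 1,4 sense with [(Ph3P)CuH]6 and equilibrate with DBU to come back at 12.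

**Further compounds**

F1 | step 17 | ring-expanded β-keto ethyl ester with free C19 hydroxyl | CC(=O)O[C@@H]1C[C@@]2(CO)C(C(=O)OCC)C(=O)C=C[C@]2(O)[C@@](C)(CC2OCCO2)[C@@H]1C
F2 | step 20 | C12 triethylsilyl ether of 29 | CC(=O)O[C@@H]1C[C@@]23COC(=O)[C@@H]2C(=O)C=C[C@]3(O)[C@@](C)(CC(O[Si](CC)(CC)CC)c2ccoc2)[C@@H]1C
F3 | step 20 | C12 triethylsilyl ether of 30 | CC(=O)O[C@@H]1C[C@@]23COC(=O)[C@@H]2C(=O)C[C@H]2c4occc4C(O[Si](CC)(CC)CC)C[C@@](C)([C@@H]1C)[C@@]23O
F4 | step 10 | C7 ketone with C8 exocyclic methylene | C=C1C(=O)C[C@@]2(C)[C@H](O[Si](C)(C)C(C)(C)C)CC=C2[C@@]1(C)CC1OCCO1
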